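All runs stem from a simulated flask on assumed constants, noise included.

The percentage point is the unit of the amber readings, and each of them scatters by 1.5 percentage points, so one early ratio of the two products says little.

- amber: left-handed substrate 0.16 M; right-handed substrate 0.16 M; coupling partner 0.16 M; free catalyst 0.80 mM; racemization catalyst 4 mM; added ligand 12 mM; run made earlier
- flask: left-handed substrate 0.16 M; coupling partner 0.320 M; free catalyst 0.80 mM; racemization catalyst 4.0 mM; added ligand 12 mM; right-handed substrate 0.16 M; time 3.0 d

amber run (percent of the left-handed substrate and right-handed substrate together charged)

| time / h | left-handed product / % | right-handed product / % | left-handed substrate / % |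
|---|---|---|---|
| 1.00 | 3 | 0 | 49 |
| 2.00 | 8 | 4 | 43 |
| 3.00 | 8 | 3 | 44 |
| 5.00 | 11 | 1 | 39 |
| 8.00 | 12 | 4 | 38 |
| 15.0 | 19 | 9 | 34 |

(readings scatter by 1.5 percentage points)

- free catalyst is single-handed; left-handed substrate and right-handed substrate are mirror images of each other, charged as a racemate, each of them at the stated concentration
- the numbers in the tables scatter with a standard deviation of 1.5 percentage points
- candidate steps: coupling partner + free catalyst + left-handed substrate -> free catalyst + left-handed product; coupling partner + free catalyst + right-handed substrate -> free catalyst + right-handed product; left-handed substrate + racemization catalyst <-> right-handed substrate + racemization catalyst; 2 free catalyst -> spent catalyst; racemization catalyst + added ligand <-> idle complex; 2 racemization catalyst <-> resting dimer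
- an excess is below zero if the other one leads

- left-handed product and right-handed product together, in percent of the left-handed substrate and right-handed substrate charged together, at 3.0 d
- excess of left-handed product over right-handed product in the product at 3.0 d
- whether the exchange between left-handed substrate and right-handed substrate keeps pace with the reaction: how far the product's excess at 3.0 d gets from its value without exchange to its value with instant exchange (above 80 % keeps pace, below 20 % hardly takes part, else lags behind)

The free catalyst is single-handed, so the two substrates need not react at the same speed, and the ratio of their two rate constants is the selectivity factor. With instant exchange the two substrates would stand equal throughout, and the excess in the product would keep one value at any conversion. Without exchange the faster substrate thins out first, and the excess falls as conversion rises. Early in a run the two cases lie close together, so low-conversion readings estimate that one value.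

Adding the 6 amber readings of each product gives 61.0 % of left-handed product and 21.0 % of right-handed product, so the amber run holds more of the left-handed product than of the right-handed one. Their difference over their sum is 48.8 %, the pooled excess, a reading that marks where the product's excess stands if the exchange keeps pace.

Whether it does is harder to read. At 15.0 h the left-handed substrate reads 34 %; the balance puts it at 31.0 % without exchange and at 36.0 % with instant exchange. Those two marks stand 5 points apart, and the reading lies 3 points above the lower mark and 2 points below the upper one, while the reading and both marks carry the scatter of 1.5 points. This one reading therefore does not separate the two cases, so this reckoning takes the pooled excess as the upper mark for the flask.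

The forecast says 75 % of product, from 60 % to 88 %, and an excess of 35 %, from 24 % to 46 %, which is below the pooled excess. Its verdict is that the exchange lags behind, because "The left-handed substrate sits only slightly above its no-exchange value".

The flask gives 72.2 % of product and an excess of 44.9 %; the exchange keeps pace, at 93 % of the way from the value without exchange to that with instant exchange.

    coupling partner + free catalyst + left-handed substrate → free catalyst + left-handed product (k = 485 M⁻² h⁻¹)
    coupling partner + free catalyst + right-handed substrate → free catalyst + right-handed product (k = 178 M⁻² h⁻¹)
    left-handed substrate + racemization catalyst ⇌ right-handed substrate + racemization catalyst, rate k3*[racemization catalyst]*[left-handed substrate] forward; the back reaction follows from the equilibrium constant (k = 194 M⁻¹ h⁻¹)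
    2 free catalyst → spent catalyst (k = 30.6 M⁻¹ h⁻¹)
    racemization catalyst + added ligand ⇌ idle complex, settled at all times (K = 5.70 M⁻¹)
    2 racemization catalyst ⇌ resting dimer (K = 120 M⁻¹, k = 790 M⁻¹ h⁻¹)

At 0.300 d in the flask, with 34.1 % reacted, the excess of right-handed over left-handed substrate is 2.23 %, while the product's excess is 44.3 %. The flask's final excess lies 3.9 points below the pooled excess. The neighbour flask with 0.080 M of coupling partner reaches 22.3 % of product at the same time and shows an excess of 46.0 %, 2.8 points below the pooled excess.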